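**Retrosynthetic overview**
1. Feature: in the cyclopentane ring (C1–C5) of the trans-hydroazulene, C3 is a lone CH2 between the secondary carbinol C2 and the tertiary isopropyl carbinol C4. C3 is taken as the carbon of nitromethane, so C2–C3 and C3–C4 are cut together (double Henry, then radical loss of NO2). This leads back to a cycloheptene with formyl on C1 and isobutyryl on C5.
2. The esters come off first: the C6 p-hydroxybenzoate (phenol masked as allyl ether), then the C2 angelate. A C6 silyl ether tells the two positions apart, and the tertiary C4 hydroxyl needs no protection.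
3. The keto aldehyde comes from a C2–O–C4(=O) butyrolactone fused on C1–C5. i-PrLi opens it, its α-alkylidene precursor takes up the C6 oxygen by conjugate borylation, and CO closes it on a C5 vinyl bromide.
4. Quaternary C1 comes from a C6 carbinol by a suprafacial [2,3]-Wittig–Still shift. The carbinol comes from CBS reduction of a 2-bromocycloheptadienone, itself made by Birch reduction of 2,5-dimethylanisole and dibromocarbene ring expansion.
5. Ring order: seven-membered ring (step 3), temporary lactone (closed in step 7, opened in step 10), cyclopentane last (step 12).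

Key step: step 12

Numbering and faces: C1 quaternary fusion carbon, C2 angelate carbinol, C3 CH2, C4 isopropyl carbinol, C5 fusion CH, C6 benzoate carbinol, C7 CH2, C8=C9 alkene (methyl on C8), C10 CH2. β is the ring face that carries the C1 methyl, α the other face.
Assumption: the nitro epimer at C3 and the C5 epimer of the lactones are drawn as expected; neither matters, because C3 is erased in step 13 and C5 is equilibrated in step 10.

**Step 1**
Reactants: 1 2,5-dimethylanisole
Product: 2 1-methoxy-2,5-dimethylcyclohexa-1,4-diene
Conditions: Li, NH3(l), t-BuOH, THF, −78 → −33 °C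
Reagents that add atoms: none
Why: Birch reduction protonates the radical anion at the two para-related ring carbons that bear no donor (C3 and C6), so methoxy and both methyl groups end up on the two isolated double bonds.

**Step 2**
Reactants: 2 1-methoxy-2,5-dimethylcyclohexa-1,4-diene; 3 bromoform
Product: 4 (±)-7,7-dibromo-1-methoxy-3,6-dimethylbicyclo[4.1.0]hept-3-ene
Conditions: KOt-Bu, pentane, −20 → 0 °C; used crude
Reagents that add atoms: none
Why: In this dibromocarbene [2+1] cycloaddition the electrophilic carbene picks the tetrasubstituted enol-ether double bond over the trisubstituted alkyl one, and only the cis fusion is possible, so 4 forms as a racemate whose stereocentres vanish in step 3.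

**Step 3**
Reactants: 4 (±)-7,7-dibromo-1-methoxy-3,6-dimethylbicyclo[4.1.0]hept-3-ene
Product: 5 2-bromo-3,6-dimethylcyclohepta-2,5-dien-1-one
Conditions: AgOAc, acetone–H2O, rt, dark
Reagents that add atoms: water, O
Why: Silver-assisted disrotatory electrocyclic opening of the gem-dibromocyclopropane (cyclopropyl to allyl cation), pushed by the methoxy group, gives a 2-bromoallyl oxocarbenium ion in the enlarged ring that water hydrolyses, so the carbonyl can only appear at C6 and the bromide at C5, while the acetate buffer keeps the skipped dienone from enolising towards a tropone.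

**Step 4**
Reactants: 5 2-bromo-3,6-dimethylcyclohepta-2,5-dien-1-one
Product: 6 (S)-2-bromo-3,6-dimethylcyclohepta-2,5-dien-1-ol
Conditions: (R)-Me-CBS oxazaborolidine [(3aR)-1-methyl-3,3-diphenyltetrahydro-1H,3H-pyrrolo[1,2-c][1,3,2]oxazaborole, 0.2 equiv], catecholborane, toluene, −78 °C
Reagents that add atoms: none
Why: In this Corey–Bakshi–Shibata reduction the 2-bromoalkenyl arm acts as the large and the C7 methylene as the small substituent, so the (R)-catalyst should deliver hydride to the face that gives the (S)-carbinol (C6–O α), and catecholborane at low temperature leaves C8=C9 alone.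

**Step 5**
Reactants: 6 (S)-2-bromo-3,6-dimethylcyclohepta-2,5-dien-1-ol; 7 tributyl(iodomethyl)stannane
Product: 8 (S)-tributyl{[(2-bromo-3,6-dimethylcyclohepta-2,5-dien-1-yl)oxy]methyl}stannane
Conditions: KH, THF, 0 °C → rt
Reagents that add atoms: none
Why: Williamson etherification of the potassium alkoxide with the primary iodide does not touch the carbinol centre.

**Step 6**
Reactants: 8 (S)-tributyl{[(2-bromo-3,6-dimethylcyclohepta-2,5-dien-1-yl)oxy]methyl}stannane
Product: 10 [(S)-2-bromo-1,5-dimethylcyclohepta-2,5-dien-1-yl]methanol, via lithiomethyl ether 9 (not isolated)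
Conditions: n-BuLi (1.05 equiv), THF, −78 °C
Reagents that add atoms: none
Why: In this Wittig–Still [2,3]-sigmatropic rearrangement tin–lithium exchange at the α-alkoxystannane should outrun bromine–lithium exchange at the hindered tetrasubstituted vinyl bromide, and the concerted suprafacial shift carries the CH2O unit from O6 to C1 on the same α face, so the C6 configuration is transferred to quaternary C1 (CH2OH α, CH3 β) while C5=C6 forms.

**Step 7**
Reactants: 10 [(S)-2-bromo-1,5-dimethylcyclohepta-2,5-dien-1-yl]methanol; 11 carbon monoxide
Product: 12 (3aR)-3a,6-dimethyl-3,3a,4,7-tetrahydro-1H-cyclohepta[c]furan-1-one (α-alkylidene lactone C2–O–C4(=O)–C5=C6)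
Conditions: Pd(PPh3)4 (5 mol %), CO (3 bar), Et3N, MeCN, 70 °C
Reagents that add atoms: none
Why: Palladium-catalysed carbonylative lactonisation of a vinyl halide bearing a homoallylic hydroxyl (oxidative addition to zerovalent palladium, CO insertion, capture of the acyl complex by the neighbouring alcohol in a five-membered ring) is a standard route to α-alkylidene butyrolactones, and it brings in C4 without any protecting group.

**Step 8**
Reactants: 12 α-alkylidene lactone
Product: 14 cis-fused 6α-hydroxy lactone (C1-CH3 β; H5 β; C6-OH α), via 6α-pinacolboryl lactone 13 (not isolated)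
Conditions: B2pin2, CuCl (5 mol %), DPEphos (bis[2-(diphenylphosphino)phenyl] ether, 5 mol %), NaOt-Bu (cat.), MeOH (2 equiv), THF, rt; then NaBO3·4H2O, THF–H2O, rt
Reagents that add atoms: sodium perborate, [Na+].[Na+].O[B-]1(O)OO[B-](O)(O)OO1 (oxygen on C6); bis(pinacolato)diboron, CC1(C)OB(OC1(C)C)B1OC(C)(C)C(C)(C)O1 (boron of 13 only)
Why: This is a conjugate β-borylation catalysed by monovalent copper followed by stereoretentive perborate oxidation, in which the lactone holds C2 in the enoate plane so the C1 methyl stands nearly perpendicular on the β face, syn-borylcupration (copper on C5, next to C1) therefore takes the α face and sets C6–O α, and enolate protonation away from boron should give the cis-fused C5 epimer that step 10 corrects.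

**Step 9**
Reactants: 14 cis-fused 6α-hydroxy lactone
Product: 15 cis-fused 6α-(tert-butyldimethylsilyloxy) lactone
Conditions: TBSOTf, 2,6-lutidine, CH2Cl2, −78 → 0 °C
Reagents that add atoms: tert-butyldimethylsilyl triflate, CC(C)(C)[Si](C)(C)OS(=O)(=O)C(F)(F)F
Why: O-silylation with the triflate and a hindered pyridine base is fast at low temperature and too weakly basic to trigger retro-aldol or β-elimination in the β-hydroxy lactone.

**Step 10**
Reactants: 15 cis-fused 6α-silyloxy lactone; 16 isopropyllithium
Product: 18 1α-hydroxymethyl-5β-isobutyryl-6α-(tert-butyldimethylsilyloxy)-1β,8-dimethylcyclohept-8-ene, via 5-epi hydroxy ketone 17 (not isolated)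
Conditions: i-PrLi (1.3 equiv), Et2O, −78 °C; MeOH quench; then K2CO3, MeOH, rt
Reagents that add atoms: none
Why: 1,2-addition of the organolithium to the lactone stops at the hemiketal alkoxide because a second addition to the hindered isopropyl ketone is blocked, and carbonate-mediated enolisation in the protic medium then equilibrates C5 to the epimer that carries hydroxymethyl, isobutyryl and silyloxy all pseudo-equatorial (acyl trans to both neighbours, H5 α), with only the C1 methyl axial.

**Step 11**
Reactants: 18 hydroxy ketone
Product: 19 1α-formyl-5β-isobutyryl-6α-(tert-butyldimethylsilyloxy)-1β,8-dimethylcyclohept-8-ene (keto aldehyde)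
Conditions: Dess–Martin periodinane, CH2Cl2, 0 °C → rt
Reagents that add atoms: none
Why: Dess–Martin oxidation of the neopentyl primary alcohol drains the open form from any hemiketal, gives a non-enolisable aldehyde, and is free of base, so C5 and the β-silyloxy ketone stay intact.

**Step 12**
Reactants: 19 keto aldehyde; 20 nitromethane
Product: 22 3α-nitro-6α-(tert-butyldimethylsilyloxy)dauc-8-ene-2β,4β-diol (trans-fused; C1-CH3 β; H5 α; isopropyl α on C4), via C2 nitro alcohol 21 (not isolated)
Conditions: CH3NO2 (20 equiv), DBU (0.3 equiv), THF, 0 °C → rt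
Reagents that add atoms: none
Why: The amidine deprotonates nitromethane, the nitronate adds to the C2 aldehyde (the isopropyl ketone is too hindered for intermolecular attack) to give 21, and the more acidic CH2NO2 group of 21 is deprotonated in turn and adds to the C4 ketone. The closest known reaction is the double Henry (nitroaldol) cyclisation of dicarbonyl compounds with nitromethane to cyclic 2-nitro-1,3-diols, and intramolecular Henry additions to ketones are known from domino Michael–Henry cyclopentane syntheses. The cyclopentane closes by a 5-(enolexo)-exo-trig attack of C3 on C4, helped by formyl and isobutyryl sitting trans-diequatorial on adjacent ring carbons, which also fixes the trans ring fusion. Every C–C bond formation is reversible, so the new centres settle thermodynamically: at C4 the isopropyl group takes the α face, away from the C5–C6 arm and the β methyl on C1; at C2 the hydroxyl takes the quasi-equatorial β position cis to the methyl, as a 17β-hydroxyl does in the D ring of a steroid, and cis to the C4 hydroxyl to which it can hydrogen-bond; at C3 the acidic centre places nitro trans to both hydroxyls, the usual outcome of such cyclisations, and is erased in step 13. The step needs the C5 proton and the C6 silyloxy group to stay untouched, and the large excess of nitromethane secures this by levelling the medium to nitronate basicity, far below what enolisation of the ketone and β-elimination require.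

**Step 13**
Reactants: 22 nitro diol
Product: 23 6α-(tert-butyldimethylsilyloxy)dauc-8-ene-2β,4β-diol
Conditions: Bu3SnH, AIBN (portionwise), toluene, 110 °C
Reagents that add atoms: none
Why: In this radical denitration with tin hydride the stannyl radical adds to a nitro oxygen, C–N scission gives the secondary C3 radical, and hydrogen abstraction leaves CH2, while hydroxyl groups β to the radical do not fragment and the neutral medium avoids retro-Henry cleavage.

**Step 14**
Reactants: 23 2β,4β-diol; 24 angelic acid
Product: 26 2β-angeloyloxy-6α-(tert-butyldimethylsilyloxy)dauc-8-en-4β-ol, via angeloyl trichlorobenzoyl anhydride 25 (not isolated)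
Conditions: 2,4,6-Cl3C6H2COCl, Et3N, toluene, rt; then 23, 80 °C
Reagents that add atoms: 2,4,6-trichlorobenzoyl chloride, O=C(Cl)c1c(Cl)cc(Cl)cc1Cl (aroyl group of 25 only)
Why: Yamaguchi-type mixed-anhydride esterification run without a nucleophilic catalyst is the known way to make angelates without Z to E isomerisation, and only the secondary C2 hydroxyl reacts because C4–OH is tertiary and C6 is silylated.

**Step 15**
Reactants: 26 C2 angelate silyl ether
Product: 27 2β-angeloyloxydauc-8-ene-4β,6α-diol
Conditions: HF·pyridine, THF, 0 °C → rt
Reagents that add atoms: none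
Why: Fluoride cleavage of the secondary silyl ether under mildly acidic, non-nucleophilic conditions should spare the angelate geometry and the tertiary alcohol.

**Step 16**
Reactants: 27 4β,6α-diol; 28 4-(allyloxy)benzoic acid
Product: 29 6α-[4-(allyloxy)benzoyloxy]-2β-angeloyloxydauc-8-en-4β-ol
Conditions: DCC, DMAP, CH2Cl2, rt
Reagents that add atoms: none
Why: Steglich esterification acylates the only reactive hydroxyl (secondary C6), the tertiary C4 alcohol being inert, and the allyl ether masks the phenol without being able to act as an acyl donor.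

**Step 17**
Reactants: 29 allyl-protected diester
Product: 30 target, 2β-angeloyloxy-6α-(4-hydroxybenzoyloxy)dauc-8-en-4β-ol
Conditions: Pd(PPh3)4 (5 mol %), morpholine, THF, rt
Reagents that add atoms: none
Why: In this Tsuji–Trost-type deallylation zerovalent palladium ionises the aryl allyl ether, whose electron-poor phenoxide is a good leaving group, and morpholine traps the π-allyl complex under neutral conditions that leave both esters, the Z alkene and the non-allylic C–O bonds untouched.

**Compound list**
1 | 2,5-dimethylanisole | COc1cc(C)ccc1C | starting material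
2 | 1-methoxy-2,5-dimethylcyclohexa-1,4-diene | COC1=C(C)CC=C(C)C1 | intermediate
3 | bromoform | BrC(Br)Br | starting material
4 | (±)-7,7-dibromo-1-methoxy-3,6-dimethylbicyclo[4.1.0]hept-3-ene (cis-fused, one enantiomer drawn) | CO[C@@]12CC(C)=CC[C@]1(C)C2(Br)Br | intermediate
5 | 2-bromo-3,6-dimethylcyclohepta-2,5-dien-1-one (achiral) | O=C1CC(C)=CCC(C)=C1Br | intermediate
6 | (S)-2-bromo-3,6-dimethylcyclohepta-2,5-dien-1-ol | O[C@H]1CC(C)=CCC(C)=C1Br | intermediate
7 | tributyl(iodomethyl)stannane | CCCC[Sn](CI)(CCCC)CCCC | starting material
8 | (S)-tributyl{[(2-bromo-3,6-dimethylcyclohepta-2,5-dien-1-yl)oxy]methyl}stannane | CCCC[Sn](CCCC)(CCCC)CO[C@H]1CC(C)=CCC(C)=C1Br | intermediate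
9 | lithiomethyl ether of 6 (not isolated) | [Li]CO[C@H]1CC(C)=CCC(C)=C1Br | intermediate
10 | [(S)-2-bromo-1,5-dimethylcyclohepta-2,5-dien-1-yl]methanol | OC[C@]1(C)CC=C(C)CC=C1Br | intermediate
11 | carbon monoxide | [C-]#[O+] | starting material
12 | (3aR)-3a,6-dimethyl-3,3a,4,7-tetrahydro-1H-cyclohepta[c]furan-1-one | O=C1OC[C@]2(C)CC=C(C)CC=C12 | intermediate
13 | cis-fused 6α-pinacolboryl lactone (not isolated) | O=C1OC[C@]2(C)CC=C(C)C[C@H](B3OC(C)(C)C(C)(C)O3)[C@H]12 | intermediate
14 | cis-fused 6α-hydroxy lactone | O=C1OC[C@]2(C)CC=C(C)C[C@H](O)[C@H]12 | intermediate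
15 | cis-fused 6α-(tert-butyldimethylsilyloxy) lactone | O=C1OC[C@]2(C)CC=C(C)C[C@H](O[Si](C)(C)C(C)(C)C)[C@H]12 | intermediate
16 | isopropyllithium | [Li]C(C)C | starting material
17 | 5-epi hydroxy ketone (isobutyryl α, not isolated) | OC[C@]1(C)CC=C(C)C[C@H](O[Si](C)(C)C(C)(C)C)[C@@H]1C(=O)C(C)C | intermediate
18 | hydroxy ketone (CH2OH α, isobutyryl β, OTBS α) | OC[C@]1(C)CC=C(C)C[C@H](O[Si](C)(C)C(C)(C)C)[C@H]1C(=O)C(C)C | intermediate
19 | keto aldehyde (CHO α, isobutyryl β, OTBS α) | O=C[C@]1(C)CC=C(C)C[C@H](O[Si](C)(C)C(C)(C)C)[C@H]1C(=O)C(C)C | intermediate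
20 | nitromethane | C[N+](=O)[O-] | starting material
21 | C2 nitro alcohol, open form (not isolated) | O[C@H](C[N+](=O)[O-])[C@]1(C)CC=C(C)C[C@H](O[Si](C)(C)C(C)(C)C)[C@H]1C(=O)C(C)C | intermediate
22 | 3α-nitro-6α-(tert-butyldimethylsilyloxy)dauc-8-ene-2β,4β-diol | O[C@@H]1[C@@H]([N+](=O)[O-])[C@@](O)(C(C)C)[C@@H]2[C@@H](O[Si](C)(C)C(C)(C)C)CC(C)=CC[C@]21C | intermediate
23 | 6α-(tert-butyldimethylsilyloxy)dauc-8-ene-2β,4β-diol | O[C@@H]1C[C@@](O)(C(C)C)[C@@H]2[C@@H](O[Si](C)(C)C(C)(C)C)CC(C)=CC[C@]21C | intermediate
24 | angelic acid, (Z)-2-methylbut-2-enoic acid | C/C=C(/C)C(=O)O | starting material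
25 | angelic 2,4,6-trichlorobenzoic anhydride (not isolated) | C/C=C(/C)C(=O)OC(=O)c1c(Cl)cc(Cl)cc1Cl | intermediate
26 | 2β-angeloyloxy-6α-(tert-butyldimethylsilyloxy)dauc-8-en-4β-ol | C/C=C(/C)C(=O)O[C@@H]1C[C@@](O)(C(C)C)[C@@H]2[C@@H](O[Si](C)(C)C(C)(C)C)CC(C)=CC[C@]21C | intermediate
27 | 2β-angeloyloxydauc-8-ene-4β,6α-diol | C/C=C(/C)C(=O)O[C@@H]1C[C@@](O)(C(C)C)[C@@H]2[C@@H](O)CC(C)=CC[C@]21C | intermediate
28 | 4-(allyloxy)benzoic acid | OC(=O)c1ccc(OCC=C)cc1 | starting material
29 | 6α-[4-(allyloxy)benzoyloxy]-2β-angeloyloxydauc-8-en-4β-ol | C/C=C(/C)C(=O)O[C@@H]1C[C@@](O)(C(C)C)[C@@H]2[C@@H](OC(=O)c3ccc(OCC=C)cc3)CC(C)=CC[C@]21C | intermediate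
30 | CNP0188626.1 | C/C=C(/C)C(=O)O[C@@H]1C[C@@](O)(C(C)C)[C@@H]2[C@@H](OC(=O)c3ccc(O)cc3)CC(C)=CC[C@]21C | target

**Total step count:** 17. **Longest linear sequence:** 17 (from 1).

**Steps most likely to fail**

1. Step 12. The intramolecular nitroaldol onto the hindered isopropyl ketone may lie on the side of the open chain. The equilibrium may also settle on another C2/C4 arrangement, or the nitro alcohol may dehydrate. The fallback replaces the nitroaldol by an intramolecular aldol.
   - From 19, MeMgBr at −78 °C adds to the aldehyde only and gives the C2 methyl carbinol F1 as an epimer mixture.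
   - Dess–Martin oxidation gives the 1,4-diketone F2.
   - LiHMDS at −78 °C deprotonates the methyl group kinetically, and the enolate closes on the C4 ketone to give the ketol F3, with isopropyl again away from the C6 arm.
   - NaBH4 attacks the C2 ketone from the α face, opposite the angular methyl as in 17-keto steroids, and gives 23, where the route resumes.

2. Step 10. The organolithium may enolise the lactone, or the carbonate may enolise the ketone, and β-elimination of the silyloxy group may follow. The C5 equilibrium may also be incomplete. The fallback carries the C6 oxygen unprotected through addition and equilibration.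
   - From 14, excess i-PrLi first makes the C6 alkoxide, which cannot leave and lowers the acidity of H5, then opens the lactone.
   - The same carbonate treatment gives the dihydroxy ketone F4.
   - TBSOTf and 2,6-lutidine silylate both hydroxyls to the bis-silyl ether F5.
   - Pyridine-buffered HF·pyridine removes the primary silyl ether selectively and gives 18.

3. Step 6. Bromine–lithium exchange may compete with tin–lithium exchange, and a [1,2]-shift or simple protonation of the carbanion may intervene. The fallback delivers the one carbon without an organolithium.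
   - From 6, heating with DMF dimethyl acetal in xylene forms the alkoxy(dimethylamino)carbene. Its suprafacial [2,3]-sigmatropic shift gives the dimethylamide F6 with the same transfer of configuration to C1.
   - LiH2NBH3 reduces the hindered tertiary amide to 10.

**Further compounds**
F1 | step 12 | C2 methyl carbinol (epimers at the new carbinol) | CC(O)[C@]1(C)CC=C(C)C[C@H](O[Si](C)(C)C(C)(C)C)[C@H]1C(=O)C(C)C
F2 | step 12 | 1α-acetyl-5β-isobutyryl 1,4-diketone | CC(=O)[C@]1(C)CC=C(C)C[C@H](O[Si](C)(C)C(C)(C)C)[C@H]1C(=O)C(C)C
F3 | step 12 | 4β-hydroxy-6α-(tert-butyldimethylsilyloxy)dauc-8-en-2-one | O=C1C[C@@](O)(C(C)C)[C@@H]2[C@@H](O[Si](C)(C)C(C)(C)C)CC(C)=CC[C@]21C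
F4 | step 10 | dihydroxy ketone (CH2OH α, isobutyryl β, OH α) | OC[C@]1(C)CC=C(C)C[C@H](O)[C@H]1C(=O)C(C)C
F5 | step 10 | bis(tert-butyldimethylsilyl) ether of F4 | CC(C)(C)[Si](C)(C)OC[C@]1(C)CC=C(C)C[C@H](O[Si](C)(C)C(C)(C)C)[C@H]1C(=O)C(C)C
F6 | step 6 | 2-bromo-N,N,1,5-tetramethylcyclohepta-2,5-diene-1-carboxamide (same spatial arrangement at C1 as 10) | CN(C)C(=O)[C@]1(C)CC=C(C)CC=C1Br
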